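**Plan**

- Feature: ring B is a hexasubstituted benzene in which the carbon bearing the free hydroxyl and the carbon bearing the lactone oxygen are para. Between them lie, on one side, the pyran-oxygen carbon and the pyran carbon, and on the other the prenyl carbon and the diaryl-ether carbon. This is the pattern a 4-alkenyl-4-hydroxy-3-alkoxycyclobutenone gives on heating.
- Cuts, in retrosynthetic order: the two MOM ethers; the pyran C–C bond to ring B (propargyl Claisen); the lactone C(=O)–O bond; the ring B C–C bond between the carbons carrying the lactone and ether oxygens (ring expansion); the carbinol–vinyl C–C bond (alkenylzinc plus cyclobutenedione); the vinyl C–O bond to the ring A phenol (copper coupling).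
- Forward: ring A is bought and decorated, ring B is built in step 10, the seven-membered lactone closes in step 11, the pyran ring in step 12, and deprotection is last.
- Stereochemistry: the target has no stereocentre. The E enol-ether geometry (syn hydrozirconation) and the racemic carbinol are both consumed when ring B aromatises.

Key step: step 10

Assumption: the carbinol of the cyclobutenone is made and used as a racemate. ArO below denotes the ring A residue 2-(methoxycarbonyl)-3,5-bis(methoxymethoxy)-6-(3-methylbut-2-en-1-yl)phenoxy. 4-Methylpent-3-en-1-ol is taken as a commercial starting material alongside prenyl bromide.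

**Route**

Step 1
Reactants: 1 methyl 2,4,6-trihydroxybenzoate; 2 prenyl bromide (1-bromo-3-methylbut-2-ene)
Product: 3 methyl 2,4,6-trihydroxy-3-(3-methylbut-2-en-1-yl)benzoate
Conditions: 2 (1.0 equiv), DBU (1.1 equiv), THF, 0 °C → rt
Reagents that add atoms: none
Why: C-alkylation of a phloroglucinol-type phenoxide with prenyl bromide is a standard route to C-prenylated acylphloroglucinols, and because 1 is symmetric the mono-C-alkylation can give only one regioisomer (O-alkylated and doubly alkylated material is separated).

Step 2
Reactants: 3 methyl 2,4,6-trihydroxy-3-(3-methylbut-2-en-1-yl)benzoate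
Product: 4 methyl 2-hydroxy-4,6-bis(methoxymethoxy)-3-(3-methylbut-2-en-1-yl)benzoate
Conditions: MOMCl (2.1 equiv), i-Pr2NEt, CH2Cl2, 0 °C
Reagents that add atoms: chloromethyl methyl ether (MOMCl), COCCl
Why: In this phenol alkylation (MOM acetal formation) the non-chelated 4-hydroxyl should react first and the second MOM group should go to the 6-hydroxyl, which is less hindered than the chelated 2-hydroxyl held between ester and prenyl group; any regioisomer is removed by chromatography.

Step 3
Reactants: 5 4-methylpent-3-en-1-ol
Product: 7 1,1-dibromo-5-methylhexa-1,4-diene, via 4-methylpent-3-enal 6 (not isolated)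
Conditions: Dess–Martin periodinane, NaHCO3, CH2Cl2, 0 °C; filter; then CBr4, PPh3, CH2Cl2, 0 °C
Reagents that add atoms: carbon tetrabromide, BrC(Br)(Br)Br
Why: Dess–Martin oxidation followed directly by Ramirez (Corey–Fuchs) dibromo-olefination, with buffered, cold, telescoped handling so that the β,γ-double bond of the aldehyde does not move into conjugation.

Step 4
Reactants: 4 methyl 2-hydroxy-4,6-bis(methoxymethoxy)-3-(3-methylbut-2-en-1-yl)benzoate; 7 1,1-dibromo-5-methylhexa-1,4-diene
Product: 8 methyl 2-{[(1Z)-1-bromo-5-methylhexa-1,4-dien-1-yl]oxy}-4,6-bis(methoxymethoxy)-3-(3-methylbut-2-en-1-yl)benzoate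
Conditions: CuI (10 mol %), 2,2'-bipyridine (20 mol %), K3PO4, 7 (1.5 equiv), toluene, 110 °C
Reagents that add atoms: none
Why: Ullmann-type copper-catalysed C–O coupling of a phenol with a 1,1-dibromoalkene, in which the less hindered bromide trans to the chain is replaced with retention to give the Z bromo enol ether.

Step 5
Reactants: 8 the Z bromo enol ether
Product: 9 methyl 4,6-bis(methoxymethoxy)-3-(3-methylbut-2-en-1-yl)-2-[(5-methylhex-4-en-1-yn-1-yl)oxy]benzoate
Conditions: t-BuOK (1.2 equiv), THF, −40 → −10 °C
Reagents that add atoms: none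
Why: Anti E2 dehydrobromination (vinyl hydrogen and bromine are trans) gives the aryl ynol ether, and the low temperature and short contact time should keep the skipped enyne from isomerising.

Step 6
Reactants: 10 diisopropyl squarate
Product: 12 3-isopropoxycyclobut-3-ene-1,2-dione, via 4-hydroxy-2,3-diisopropoxycyclobut-2-en-1-one 11 (not isolated)
Conditions: LiAlH(O-t-Bu)3, THF, −78 → 0 °C; aqueous work-up; then conc. HCl (cat.), CH2Cl2, rt
Reagents that add atoms: none
Why: Mono-1,2-reduction of one squarate carbonyl followed by acid-promoted loss of isopropanol is the established route from dialkyl squarates to alkyl semisquarates.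

Step 7
Reactants: 12 3-isopropoxycyclobut-3-ene-1,2-dione
Product: 13 semisquaric acid (3-hydroxycyclobut-3-ene-1,2-dione)
Conditions: 6 M aq. HCl, THF, 40 °C; evaporate
Reagents that add atoms: water, O
Why: Acid hydrolysis of a vinylogous ester by addition–elimination at the alkoxy-bearing carbon gives the stable, strongly acidic vinylogous acid.

Step 8
Reactants: 13 semisquaric acid; 14 2-methylbut-3-yn-2-ol
Product: 16 3-[(2-methylbut-3-yn-2-yl)oxy]cyclobut-3-ene-1,2-dione, via 3-chlorocyclobut-3-ene-1,2-dione 15 (not isolated)
Conditions: (COCl)2, DMF (cat.), CH2Cl2, 0 °C → rt; evaporate; then LiOC(CH3)2C≡CH (from 14 and n-BuLi, 0.98 equiv, THF, −78 °C), −78 → −30 °C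
Reagents that add atoms: none
Why: The vinylogous acid is converted into its vinylogous acid chloride and this is alcoholysed by addition–elimination with the O-lithiated tertiary propargylic alcohol, which circumvents the unfavourable direct exchange of a secondary for a tertiary alkoxy group.

Step 9
Reactants: 9 the aryl ynol ether; 16 3-[(2-methylbut-3-yn-2-yl)oxy]cyclobut-3-ene-1,2-dione
Product: 19 racemic 4-hydroxy-4-[(1E)-1-(ArO)-5-methylhexa-1,4-dien-2-yl]-3-[(2-methylbut-3-yn-2-yl)oxy]cyclobut-2-en-1-one, via alkenylzirconocene chloride 17 (not isolated), via alkenyl(methyl)zinc 18 (not isolated)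
Conditions: Cp2Zr(H)Cl (1.05 equiv), CH2Cl2, rt; Me2Zn (1.05 equiv), toluene, −78 °C; then 16, −78 → 0 °C; aq. NH4Cl
Reagents that add atoms: none
Why: Proposed new method: syn hydrozirconation of the ynol ether should place zirconium on the carbon remote from oxygen and so fix the E geometry; exchange with Me2Zn gives an alkenyl(methyl)zinc covalent enough not to expel the anti-periplanar aryloxide (the failure mode expected for the lithium or magnesium reagent, as in the ring opening of 3-metallated benzofurans), and this reagent should add to the ketone-like carbonyl of 16 flanked by the alkoxy-bearing carbon rather than to the vinylogous ester carbonyl, as hard organometallics do with alkoxycyclobutenediones; the closest known reaction type is the hydrozirconation–zinc transmetalation–1,2-addition of alkenyl groups to aldehydes and α-keto esters, and the new carbinol centre forms as a racemate that is erased in step 10.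

Step 10
Reactants: 19 the racemic 4-alkenyl-4-hydroxy-3-alkoxycyclobutenone
Product: 22 methyl 2-{3,6-dihydroxy-4-[(2-methylbut-3-yn-2-yl)oxy]-2-(3-methylbut-2-en-1-yl)phenoxy}-4,6-bis(methoxymethoxy)-3-(3-methylbut-2-en-1-yl)benzoate, via dienylketene 20 (not isolated), via cyclohexa-2,4-dienone 21 (not isolated)
Conditions: degassed toluene, 95 °C, argon
Reagents that add atoms: none
Why: Heating opens the cyclobutenone by a conrotatory 4π electrocyclic reaction in which the carbinol hydroxyl rotates outward and the alkenyl group inward, giving dienylketene 20 with the ketene carbon and the enol-ether terminus on the same side. A thermally allowed disrotatory 6π electrocyclisation then joins the ketene carbon to the aryloxy-bearing vinyl carbon and closes ring B as cyclohexa-2,4-dienone 21, which enolises to the hydroquinone. The closest known reaction type is the thermal ring expansion of squarate-derived 4-alkenyl-4-hydroxycyclobutenones to highly oxygenated hydroquinones. No stereocentre survives, since the racemic carbinol and the transient sp3 carbon of 21 both become aromatic carbons and the enol-ether geometry is lost on tautomerisation. The required substitution pattern (new phenol para to the former carbinol oxygen, propargyloxy carbon and ring hydrogen between them on one side, prenyl and aryloxy carbons on the other) was fixed in step 9 by attack at the ketone-like carbonyl and is delivered here by the donor-outward torquoselectivity. Working below about 100 °C without oxygen should keep the aryl propargyl ether from rearranging while the neighbouring phenol is still free and keep the hydroquinone from oxidising to the quinone.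

Step 11
Reactants: 22 the ring B hydroquinone diaryl ether
Product: 23 the depsidone (seven-membered lactone between the ring B hydroxyl ortho to the diaryl-ether oxygen and the ring A carboxyl) that keeps the free ring B hydroxyl, the 1,1-dimethylpropargyl ether, both prenyl groups and both MOM ethers
Conditions: Cs2CO3 (0.3 equiv), powdered 4 Å molecular sieves, degassed DMF, 60 °C, argon
Reagents that add atoms: none
Why: Base-catalysed intramolecular transesterification (lactonisation) in which only the hydroxyl ortho to the ether oxygen can reach the ester, the other phenol serving as proton source for the expelled methoxide and the sieves removing methanol to pull the equilibrium toward the aryl ester.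

Step 12
Reactants: 23 the propargyl ether depsidone
Product: 27 the bis-MOM ether of the target (2,2-dimethyl-2H-pyran fused to ring B), via allenyl dienone 24 (not isolated), via ortho-allenylphenol 25 (not isolated), via ortho-quinone methide 26 (not isolated)
Conditions: degassed o-xylene, 135 °C, argon
Reagents that add atoms: none
Why: Aryl propargyl ether Claisen rearrangement to the only free ortho carbon, followed by enolisation, 1,5-hydrogen shift and oxa-6π electrocyclisation, is the standard 2,2-dimethylchromene synthesis, and with the other neighbouring oxygen already acylated only the desired phenol can close the pyran ring.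

Step 13
Reactants: 27 the bis-MOM ether of the target
Product: 28 CNP0263700.0
Conditions: 2 M aq. HCl, i-PrOH/THF, 45 °C
Reagents that add atoms: none
Why: Mild acid hydrolysis of aryl MOM acetals is routinely used on ortho-prenylated phenols without chroman formation, and the non-methanolic medium avoids opening the hindered aryl lactone.

**Compound list**

1 | methyl 2,4,6-trihydroxybenzoate | COC(=O)c1c(O)cc(O)cc1O | starting material
2 | prenyl bromide (1-bromo-3-methylbut-2-ene) | CC(C)=CCBr | starting material
3 | methyl 2,4,6-trihydroxy-3-(3-methylbut-2-en-1-yl)benzoate | COC(=O)c1c(O)cc(O)c(CC=C(C)C)c1O | intermediate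
4 | methyl 2-hydroxy-4,6-bis(methoxymethoxy)-3-(3-methylbut-2-en-1-yl)benzoate | COC(=O)c1c(OCOC)cc(OCOC)c(CC=C(C)C)c1O | intermediate
5 | 4-methylpent-3-en-1-ol | CC(C)=CCCO | starting material
6 | 4-methylpent-3-enal | CC(C)=CCC=O | intermediate
7 | 1,1-dibromo-5-methylhexa-1,4-diene | CC(C)=CCC=C(Br)Br | intermediate
8 | methyl 2-{[(1Z)-1-bromo-5-methylhexa-1,4-dien-1-yl]oxy}-4,6-bis(methoxymethoxy)-3-(3-methylbut-2-en-1-yl)benzoate | COC(=O)c1c(OCOC)cc(OCOC)c(CC=C(C)C)c1O/C(Br)=C/CC=C(C)C | intermediate
9 | methyl 4,6-bis(methoxymethoxy)-3-(3-methylbut-2-en-1-yl)-2-[(5-methylhex-4-en-1-yn-1-yl)oxy]benzoate | COC(=O)c1c(OCOC)cc(OCOC)c(CC=C(C)C)c1OC#CCC=C(C)C | intermediate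
10 | diisopropyl squarate | CC(C)OC1=C(OC(C)C)C(=O)C1=O | starting material
11 | racemic 4-hydroxy-2,3-diisopropoxycyclobut-2-en-1-one | CC(C)OC1=C(OC(C)C)C(O)C1=O | intermediate
12 | 3-isopropoxycyclobut-3-ene-1,2-dione | CC(C)OC1=CC(=O)C1=O | intermediate
13 | semisquaric acid (3-hydroxycyclobut-3-ene-1,2-dione) | OC1=CC(=O)C1=O | intermediate
14 | 2-methylbut-3-yn-2-ol | CC(C)(O)C#C | starting material
15 | 3-chlorocyclobut-3-ene-1,2-dione | ClC1=CC(=O)C1=O | intermediate
16 | 3-[(2-methylbut-3-yn-2-yl)oxy]cyclobut-3-ene-1,2-dione | C#CC(C)(C)OC1=CC(=O)C1=O | intermediate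
17 | chlorobis(cyclopentadienyl)[(1E)-1-(ArO)-5-methylhexa-1,4-dien-2-yl]zirconium | COC(=O)c1c(OCOC)cc(OCOC)c(CC=C(C)C)c1O/C=C(\CC=C(C)C)[Zr](Cl)(C1C=CC=C1)C1C=CC=C1 | intermediate
18 | [(1E)-1-(ArO)-5-methylhexa-1,4-dien-2-yl](methyl)zinc | COC(=O)c1c(OCOC)cc(OCOC)c(CC=C(C)C)c1O/C=C(\CC=C(C)C)[Zn]C | intermediate
19 | racemic 4-hydroxy-4-[(1E)-1-(ArO)-5-methylhexa-1,4-dien-2-yl]-3-[(2-methylbut-3-yn-2-yl)oxy]cyclobut-2-en-1-one | O=C1C=C(OC(C)(C)C#C)C1(O)/C(CC=C(C)C)=C/Oc1c(CC=C(C)C)c(OCOC)cc(OCOC)c1C(=O)OC | intermediate
20 | dienylketene from ring opening of 19 (hydroxyl outward, alkenyl inward) | O=C=C/C(OC(C)(C)C#C)=C(O)\C(CC=C(C)C)=C\Oc1c(CC=C(C)C)c(OCOC)cc(OCOC)c1C(=O)OC | intermediate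
21 | racemic 6-(ArO)-4-hydroxy-3-[(2-methylbut-3-yn-2-yl)oxy]-5-(3-methylbut-2-en-1-yl)cyclohexa-2,4-dien-1-one | O=C1C=C(OC(C)(C)C#C)C(O)=C(CC=C(C)C)C1Oc1c(CC=C(C)C)c(OCOC)cc(OCOC)c1C(=O)OC | intermediate
22 | methyl 2-{3,6-dihydroxy-4-[(2-methylbut-3-yn-2-yl)oxy]-2-(3-methylbut-2-en-1-yl)phenoxy}-4,6-bis(methoxymethoxy)-3-(3-methylbut-2-en-1-yl)benzoate | CC(C)=CCc1c(O)c(OC(C)(C)C#C)cc(O)c1Oc1c(CC=C(C)C)c(OCOC)cc(OCOC)c1C(=O)OC | intermediate
23 | depsidone with free ring B hydroxyl, 1,1-dimethylpropargyl ether, two prenyl groups and two MOM ethers | CC(C)=CCc1c(O)c(OC(C)(C)C#C)cc2c1Oc1c(CC=C(C)C)c(OCOC)cc(OCOC)c1C(=O)O2 | intermediate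
24 | allenyl dienone from the [3,3] shift of 23 (racemic) | CC(C)=CCC1=C(O)C(=O)C(C=C=C(C)C)C2=C1Oc1c(CC=C(C)C)c(OCOC)cc(OCOC)c1C(=O)O2 | intermediate
25 | ortho-allenylphenol (catechol tautomer of 24) | CC(C)=CCc1c(O)c(O)c(C=C=C(C)C)c2c1Oc1c(CC=C(C)C)c(OCOC)cc(OCOC)c1C(=O)O2 | intermediate
26 | ortho-quinone methide from the 1,5-hydrogen shift of 25 | CC(C)=CCC1=C(O)C(=O)/C(=C\C=C(C)C)C2=C1Oc1c(CC=C(C)C)c(OCOC)cc(OCOC)c1C(=O)O2 | intermediate
27 | bis(methoxymethyl) ether of the target at the two ring A hydroxyls | CC(C)=CCc1c(O)c2c(c3c1Oc1c(CC=C(C)C)c(OCOC)cc(OCOC)c1C(=O)O3)C=CC(C)(C)O2 | intermediate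
28 | CNP0263700.0 | CC(C)=CCc1c(O)c2c(c3c1Oc1c(CC=C(C)C)c(O)cc(O)c1C(=O)O3)C=CC(C)(C)O2 | target

**Step count**

Total: 13 steps. Longest linear sequence: 9 steps (1, 2, 4, 5, 9, 10, 11, 12, 13).

**Steps most likely to fail**

Step 9. The alkenylzinc may add too slowly to the dione, or methyl transfer and incomplete zirconium-to-zinc exchange may compete. The fallback sets out from 9 and comes back at 19, using known chemistry only. Hydrozirconation of 9 as before, quenched with I2 (THF, 0 °C), should give the alkenyl iodide F1 with the same geometry. Iodine–lithium exchange with t-BuLi (2 equiv, Et2O/THF, −100 °C) gives the alkenyllithium F2, which is transferred within minutes onto 16 at −100 → −78 °C to give 19. This is the classical alkenyllithium addition to an alkoxycyclobutenedione; the price is the tendency of F2 to lose aryloxide by anti elimination, hence the very low temperature.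

Step 4. The doubly ortho-substituted, ester-chelated phenol may couple too slowly, so that base-induced dehydrobromination or isomerisation of 7 takes over. The fallback sets out from 4 and comes back at 9, bypassing 8 and step 5. Trichloroethylene and K2CO3 in DMF at 70 °C give the (E)-1,2-dichlorovinyl ether F3, by addition of the phenoxide to dichloroacetylene formed in situ, a sterically undemanding electrophile. n-BuLi (2.2 equiv, THF, −90 °C) converts F3 into the lithium aryloxyacetylide F4, which is alkylated with prenyl bromide 2 under CuBr·SMe2 catalysis to give 9. The hindered methyl ester is expected to outlast the brief exposure to n-BuLi at this temperature.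

Step 11. The transesterification equilibrium may stay on the side of the methyl ester, attack on the di-ortho-substituted ester may be slow, and the hydroquinone may oxidise to the quinone under base if air enters. The fallback sets out from 22 and comes back at 23. SN2 demethylation with LiSPr in DMPU at rt attacks the methyl group, not the hindered carbonyl, and gives the carboxylic acid F5. Carbodiimide lactonisation (EDC·HCl, DMAP, CH2Cl2, high dilution, rt) then closes the seven-membered ring irreversibly to 23.

**Further compounds**

F1 | step 9 | methyl 2-{[(1E)-2-iodo-5-methylhexa-1,4-dien-1-yl]oxy}-4,6-bis(methoxymethoxy)-3-(3-methylbut-2-en-1-yl)benzoate | COC(=O)c1c(OCOC)cc(OCOC)c(CC=C(C)C)c1O/C=C(\CC=C(C)C)I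
F2 | step 9 | [(1E)-1-(ArO)-5-methylhexa-1,4-dien-2-yl]lithium | COC(=O)c1c(OCOC)cc(OCOC)c(CC=C(C)C)c1O/C=C(\CC=C(C)C)[Li]
F3 | step 4 | methyl 2-{[(E)-1,2-dichloroethenyl]oxy}-4,6-bis(methoxymethoxy)-3-(3-methylbut-2-en-1-yl)benzoate | COC(=O)c1c(OCOC)cc(OCOC)c(CC=C(C)C)c1O/C(Cl)=C\Cl
F4 | step 4 | lithium (ArO)acetylide | COC(=O)c1c(OCOC)cc(OCOC)c(CC=C(C)C)c1OC#C[Li]
F5 | step 11 | 2-{3,6-dihydroxy-4-[(2-methylbut-3-yn-2-yl)oxy]-2-(3-methylbut-2-en-1-yl)phenoxy}-4,6-bis(methoxymethoxy)-3-(3-methylbut-2-en-1-yl)benzoic acid | CC(C)=CCc1c(O)c(OC(C)(C)C#C)cc(O)c1Oc1c(CC=C(C)C)c(OCOC)cc(OCOC)c1C(=O)O
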